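The route rests on the C8–C9 bond of the ten-membered ring: both carbons are oxygenated (tertiary C8–OH on the γ-lactone ring; C9–OAc beside ring-fusion carbon C10), so both are carbonyl-derived and of like polarity. A SmI2 ketyl (pinacol) macrocyclisation unites them, closing the ten-membered carbocycle and setting C8 and C9 as the cis-diol in one operation. The precursor is an open-chain keto aldehyde: the fully substituted cyclohexane (from an enzymatically desymmetrised dione) carrying the C9 aldehyde on C10, linked through C2–C7 (enoate included, by Horner–Wadsworth–Emmons union) to a C8 β-keto ester with a C7 silyloxy group; lactonisation onto C19 follows.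

Key step: step 29

Remark: briarane numbering (C1–C20) is used for all intermediates and β denotes the face of the six-membered ring that carries the C15 methyl group; C17 is carried as an epimer mixture from step 23 and is fixed under thermodynamic control in step 31.

Step 1
Reactants: 1 2-methylcyclohexane-1,3-dione
Product: 2 2-allyl-2-methylcyclohexane-1,3-dione
Conditions: allyl bromide, 1 M NaOH (aq), rt
Reagents that add atoms: allyl bromide, C=CCBr
Why: C-allylation (SN2) of the cyclic 1,3-dione enolate in aqueous base should give the 2,2-disubstituted dione; no stereocentre is formed.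

Step 2
Reactants: 2 2-allyl-2-methylcyclohexane-1,3-dione
Product: 3 (2S,3S)-2-allyl-3-hydroxy-2-methylcyclohexan-1-one
Conditions: baker's yeast (Saccharomyces cerevisiae), sucrose, H2O, 30 °C
Reagents that add atoms: none
Why: Enzymatic desymmetrising reduction of one of the two enantiotopic carbonyl groups (baker's yeast reduction of a 2,2-disubstituted cyclohexane-1,3-dione) should set the C14 carbinol (S) and with it the quaternary C1 (S), the hydroxyl ending cis to the allyl group.

Step 3
Reactants: 3 (2S,3S)-2-allyl-3-hydroxy-2-methylcyclohexan-1-one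
Product: 4 (2S,3S)-2-allyl-3-(tert-butyldimethylsilyloxy)-2-methylcyclohexan-1-one
Conditions: TBSCl, imidazole, DMF, rt
Reagents that add atoms: tert-butyldimethylsilyl chloride, CC(C)(C)[Si](C)(C)Cl
Why: Standard silylation of the secondary alcohol protects the β-hydroxy ketone against retro-aldol cleavage in the basic steps that follow; no stereocentre is touched.

Step 4
Reactants: 4 (2S,3S)-2-allyl-3-(tert-butyldimethylsilyloxy)-2-methylcyclohexan-1-one
Product: 5 (2S,3S)-2-allyl-3-(tert-butyldimethylsilyloxy)-2,6-dimethylcyclohexan-1-one (C11 epimers)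
Conditions: LiN(i-Pr)2, THF, −78 °C; then MeI, −78 → 0 °C
Reagents that add atoms: iodomethane, CI
Why: Kinetic lithium enolate formation can only occur toward C11 because C1 is quaternary, and enolate C-methylation gives the C11 methyl ketone; the C11 configuration is irrelevant because C11 becomes sp2 in step 5.

Step 5
Reactants: 5 C11-methyl ketone (C11 epimers)
Product: 6 (5S,6S)-6-allyl-5-(tert-butyldimethylsilyloxy)-2,6-dimethylcyclohex-2-en-1-one
Conditions: IBX, DMSO/toluene, 75 °C
Reagents that add atoms: none
Why: IBX-mediated α,β-dehydrogenation of the ketone should give the conjugated 2-methyl enone (C11=C12), the only possible regiochemistry since C1 bears no hydrogen.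

Step 6
Reactants: 6 (5S,6S)-6-allyl-5-(tert-butyldimethylsilyloxy)-2,6-dimethylcyclohex-2-en-1-one
Product: 7 (5S,6S)-6-allyl-5-(tert-butyldimethylsilyloxy)-1-[(methoxymethoxy)methyl]-2,6-dimethylcyclohex-2-en-1-ol (C10 epimers)
Conditions: Bu3SnCH2OCH2OMe, n-BuLi, THF, −78 °C; then 6, −78 °C; H2O
Reagents that add atoms: tributyl[(methoxymethoxy)methyl]stannane, CCCC[Sn](CCCC)(CCCC)COCOC
Why: Tin–lithium exchange gives (methoxymethoxy)methyllithium, a hard hydroxymethyl-anion equivalent that should add 1,2 to the enone carbonyl and so introduce C9; the new carbinol centre at C10 is erased in step 7.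

Step 7
Reactants: 7 tertiary allylic alcohol (C10 epimers)
Product: 8 (4R,5S)-4-allyl-5-(tert-butyldimethylsilyloxy)-3-[(methoxymethoxy)methyl]-2,4-dimethylcyclohex-2-en-1-one
Conditions: pyridinium chlorochromate, 4 Å molecular sieves, CH2Cl2, rt
Reagents that add atoms: none
Why: Babler–Dauben oxidative transposition: the chromate ester of the tertiary allylic alcohol undergoes a [3,3] shift to C12 and is oxidised, which should give the transposed enone with the C12 ketone and the tetrasubstituted C10=C11 alkene.

Step 8
Reactants: 8 transposed enone with allyl group at C1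
Product: 9 (4R,5S)-5-(tert-butyldimethylsilyloxy)-3-[(methoxymethoxy)methyl]-2,4-dimethyl-4-[(E)-prop-1-enyl]cyclohex-2-en-1-one
Conditions: RuHCl(CO)(PPh3)3 (cat.), toluene, 80 °C
Reagents that add atoms: none
Why: Ruthenium-hydride-catalysed alkene isomerisation (hydrometalation and β-hydride elimination) should move the terminal double bond into the more stable internal position next to C1, leaving the tetrasubstituted enone untouched.

Step 9
Reactants: 9 propenyl enone
Product: 11 (1R,6S)-6-(tert-butyldimethylsilyloxy)-2-[(methoxymethoxy)methyl]-1,3-dimethyl-4-oxocyclohex-2-ene-1-carbaldehyde (C2 aldehyde), via ozonide 10 (not isolated)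
Conditions: O3, CH2Cl2, −78 °C; then PPh3, −78 °C → rt
Reagents that add atoms: ozone, [O-][O+]=O
Why: Ozonolysis should cleave the electron-rich disubstituted propenyl alkene much faster than the electron-poor tetrasubstituted enone alkene, and reductive work-up of the ozonide gives the neopentyl C2 aldehyde.

Step 10
Reactants: 11 C2 aldehyde
Product: 13 (2R)-homoallylic alcohol (11 with CHO replaced by (R)-CH(OH)CH2CH=CH2), via borinate 12 (not isolated)
Conditions: (+)-B-methoxydiisopinocampheylborane, allylmagnesium bromide, Et2O, −78 → 25 °C; then 11, −78 °C; then ethanolamine, rt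
Reagents that add atoms: allylmagnesium bromide, C=CC[Mg]Br
Why: Brown allylboration: the reagent-controlled chair transition state of (+)-B-allyldiisopinocampheylborane should deliver the allyl group to the Re face of the aldehyde (2R carbinol) against the substrate bias, and the aldehyde reacts in preference to the hindered enone ketone.

Step 11
Reactants: 13 (2R)-homoallylic alcohol
Product: 14 (2R)-homoallylic acetate
Conditions: Ac2O, pyridine, DMAP (cat.), CH2Cl2, rt
Reagents that add atoms: acetic anhydride, CC(=O)OC(C)=O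
Why: DMAP-catalysed acetylation installs the C2 acetate of the target and blocks the hydroxyl for the steps that follow.

Step 12
Reactants: 14 (2R)-homoallylic acetate
Product: 17 C4 primary alcohol (C2 acetoxy, C3H2, C4H2OH), via ozonide 15 (not isolated), via aldehyde 16 (not isolated)
Conditions: O3, CH2Cl2, −78 °C; PPh3, −78 → 0 °C; then NaBH(OAc)3, AcOH, 0 °C → rt
Reagents that add atoms: ozone, [O-][O+]=O
Why: Ozonolysis of the only electron-rich alkene followed by in situ reduction with NaBH(OAc)3, which should reduce the aldehyde but not the hindered enone ketone and is not basic enough to cause acetyl migration, shortens the chain to the C4 primary alcohol.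

Step 13
Reactants: 17 C4 primary alcohol
Product: 18 C4 primary iodide
Conditions: I2, PPh3, imidazole, CH2Cl2, 0 °C → rt
Reagents that add atoms: iodine, II
Why: Appel-type iodination should convert the primary alcohol into the iodide by SN2 displacement of the oxyphosphonium ion.

Step 14
Reactants: 18 C4 primary iodide
Product: 19 phosphonoacetate (C5 epimers) with C12 enone and C14 silyl ether
Conditions: NaH, trimethyl phosphonoacetate (excess), DMF, 0 °C → rt
Reagents that add atoms: trimethyl phosphonoacetate, COC(=O)CP(=O)(OC)OC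
Why: SN2 alkylation of the sodium salt of trimethyl phosphonoacetate by the primary iodide forms the C4–C5 bond and brings in C16 and the phosphonate for the later olefination; the stabilised anion is too weak a base to enolise the ketone, and the new C5 centre is lost in step 26.

Step 15
Reactants: 19 phosphonoacetate with C14 silyl ether
Product: 20 14α-hydroxy enone
Conditions: HF·pyridine, THF, 0 °C → rt
Reagents that add atoms: none
Why: Fluoride-mediated cleavage of the silyl ether frees the C14 hydroxyl needed to direct steps 16 and 18; acetate, acetal and phosphonate should be stable to HF·pyridine.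

Step 16
Reactants: 20 14α-hydroxy enone
Product: 21 12β,14α-diol (C10=C11 alkene retained)
Conditions: Me4NBH(OAc)3, MeCN/AcOH, −20 °C
Reagents that add atoms: none
Why: Evans–Saksena reduction: the alkoxy(acetoxy)borohydride formed at the C14 oxygen delivers hydride intramolecularly to the α face of the C12 carbonyl, which should give the 1,3-anti (12β,14α) diol.

Step 17
Reactants: 21 12β,14α-diol
Product: 22 12β-tert-butyldimethylsilyl ether (14α-OH free)
Conditions: TBSCl, imidazole, DMF, 0 °C
Reagents that add atoms: tert-butyldimethylsilyl chloride, CC(C)(C)[Si](C)(C)Cl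
Why: Silylation should occur selectively at the allylic C12 hydroxyl, because the C14 hydroxyl is neopentyl-like (flanked by quaternary C1) and far more hindered.

Step 18
Reactants: 22 12β-silyl ether with free 14α-OH
Product: 23 saturated six-membered ring (10α-H, 11α-H; C9 and C20 both β)
Conditions: H2 (1 atm), [Ir(cod)(PCy3)(py)]PF6 (cat.), CH2Cl2, rt
Reagents that add atoms: none
Why: Hydroxyl-directed homogeneous hydrogenation: the cationic iridium catalyst binds the α-oriented C14 hydroxyl and should add H2 syn to the α face of the tetrasubstituted alkene (the β face is also shielded by the C15 methyl and the C12 silyl ether), setting C10 (H α, C9 β) and C11 (H α, methyl β) together.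

Step 19
Reactants: 23 saturated ring with free 14α-OH
Product: 24 2,14-diacetate phosphonate (C1–C5, C9–C16 fragment)
Conditions: Ac2O, pyridine, DMAP (cat.), 40 °C
Reagents that add atoms: acetic anhydride, CC(=O)OC(C)=O
Why: DMAP-catalysed acetylation of the hindered C14 hydroxyl installs the second acetate of the target.

Step 20
Reactants: 25 (S)-but-3-ene-1,2-diol
Product: 26 (S)-1,2-bis(tert-butyldimethylsilyloxy)but-3-ene
Conditions: TBSCl (2.5 equiv), imidazole, DMF, rt
Reagents that add atoms: tert-butyldimethylsilyl chloride, CC(C)(C)[Si](C)(C)Cl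
Why: Both hydroxyls are silylated under standard conditions; the stereocentre (C7 of the target) is not involved.

Step 21
Reactants: 26 (S)-1,2-bis(tert-butyldimethylsilyloxy)but-3-ene
Product: 27 (S)-2-(tert-butyldimethylsilyloxy)but-3-en-1-ol
Conditions: HF·pyridine, pyridine, THF, 0 °C
Reagents that add atoms: none
Why: Primary silyl ethers are cleaved by buffered HF·pyridine much faster than secondary ones, which should give the primary alcohol selectively.

Step 22
Reactants: 27 (S)-2-(tert-butyldimethylsilyloxy)but-3-en-1-ol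
Product: 28 (S)-2-(tert-butyldimethylsilyloxy)but-3-enal
Conditions: Dess–Martin periodinane, NaHCO3, CH2Cl2, 0 °C
Reagents that add atoms: none
Why: Dess–Martin oxidation under buffered non-basic conditions should give the α-silyloxy β,γ-unsaturated aldehyde without epimerisation or double-bond migration; it is used at once.

Step 23
Reactants: 28 (S)-2-(tert-butyldimethylsilyloxy)but-3-enal
Product: 29 methyl (4S)-3-hydroxy-2-methyl-4-(tert-butyldimethylsilyloxy)hex-5-enoate (C8 and C17 epimers)
Conditions: LiN(i-Pr)2, THF, −78 °C; methyl propanoate; then 28, −78 °C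
Reagents that add atoms: methyl propanoate, CCC(=O)OC
Why: Aldol addition of the lithium enolate of methyl propanoate forms the C8–C17 bond; the two new centres need no control, since C8 is oxidised in step 28 and C17 is equilibrated in step 31.

Step 24
Reactants: 29 aldol adduct (C8 and C17 epimers)
Product: 30 methyl (4S)-3-(methoxymethoxy)-2-methyl-4-(tert-butyldimethylsilyloxy)hex-5-enoate
Conditions: MeOCH2Cl, i-Pr2NEt, CH2Cl2, 0 °C → rt
Reagents that add atoms: chloromethyl methyl ether, COCCl
Why: Alkylation of the hydroxyl with chloromethyl methyl ether gives the acetal, chosen so that the C8 and C9 oxygens can later be unmasked together.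

Step 25
Reactants: 30 methoxymethyl ether with terminal vinyl group
Product: 32 methyl 3-(methoxymethoxy)-2-methyl-5-oxo-4-(tert-butyldimethylsilyloxy)pentanoate (C6 aldehyde; C7 as in 25), via ozonide 31 (not isolated)
Conditions: O3, CH2Cl2, −78 °C; then PPh3, −78 °C → rt
Reagents that add atoms: ozone, [O-][O+]=O
Why: Ozonolysis of the terminal vinyl group and reductive work-up should give the α-silyloxy aldehyde (C6) without touching the other groups.

Step 26
Reactants: 24 2,14-diacetate phosphonate; 32 C6 aldehyde
Product: 33 open-chain enoate (C5=C6 with C4 cis to C7; C8 and C9 as methoxymethyl ethers)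
Conditions: LiCl, DBU, MeCN, 0 °C → rt
Reagents that add atoms: none
Why: Horner–Wadsworth–Emmons olefination under Masamune–Roush conditions (mild enough to avoid epimerisation at C7) should form the C5=C6 bond with the usual preference of α-alkyl phosphonoacetates for the isomer with the ester trans to the aldehyde-derived substituent, that is C4 cis to C7 as in the target.

Step 27
Reactants: 33 open-chain enoate bis(methoxymethyl) ether
Product: 35 8,9-diol (C9 primary, C8 secondary hydroxyl), via bis(bromomethyl) ether 34 (not isolated)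
Conditions: Me2BBr, CH2Cl2, −78 °C; then NaHCO3 (aq), THF
Reagents that add atoms: none
Why: Bromodimethylborane cleaves methoxymethyl acetals at −78 °C via the bromomethyl ethers, which hydrolyse on work-up, and should leave silyl ethers, acetates and esters intact, freeing the C8 and C9 hydroxyls together.

Step 28
Reactants: 35 8,9-diol
Product: 36 keto aldehyde (C9 aldehyde on C10; C8 ketone of a β-keto ester)
Conditions: Dess–Martin periodinane, NaHCO3, CH2Cl2, 0 °C → rt
Reagents that add atoms: none
Why: Dess–Martin oxidation of both hydroxyls under buffered conditions should give the C9 aldehyde and the C8 ketone without basic reagents that would epimerise C7 or C10; the product is used directly.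

Step 29
Reactants: 36 keto aldehyde
Product: 37 ten-membered carbocycle with cis-8α,9α-diol (C8 and C9 configured as in the target)
Conditions: SmI2 (3 equiv), THF, slow addition of 36 (2 mM final), −78 → 0 °C; pH 7 buffer
Reagents that add atoms: none
Why: SmI2 transfers one electron to the samarium-chelated β-keto ester carbonyl (or to the aldehyde) to give a ketyl, which adds to the second carbonyl held on the same samarium centre, and a second electron transfer gives the trivalent-samarium diolate that is protonated on work-up; this is an intramolecular pinacol coupling of a keto aldehyde, the closest known reaction type being the SmI2 pinacol cyclisation of β-keto esters bearing a tethered aldehyde and the low-valent-metal pinacol closure of medium carbocycles. The ten-membered carbocycle C1–C10 closes in the 10-exo-trig mode, the ketyl carbon attacking a carbonyl carbon whose oxygen stays outside the new ring. The configuration at C8 is controlled by C7 (bond formation anti to the C7–OSi bond, C17 branch next to H7, polar Felkin–Anh) and that at C9 by C10 (approach anti to quaternary C1 past H10, Felkin–Anh); both preferences lead to the target configurations and are met together in the samarium-bridged array with the two oxygens syn, which corresponds to the cis-8α,9α-diol. The step needs chemoselectivity for the two carbonyls over the C5=C6 enoate and over reductive loss of the C7 silyloxy group, which omitting HMPA and proton donors should secure (enoate reduction and C–O cleavage are then slow relative to ketyl coupling), and it needs ring closure rather than dimerisation, which slow addition at high dilution should secure.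

Step 30
Reactants: 37 macrocyclic cis-8,9-diol
Product: 38 9-acetate (tertiary 8-OH free)
Conditions: Ac2O, pyridine, DMAP (cat.), CH2Cl2, 0 °C → rt
Reagents that add atoms: acetic anhydride, CC(=O)OC(C)=O
Why: DMAP-catalysed acetylation should occur at the secondary C9 hydroxyl only, the tertiary C8 hydroxyl being too hindered, and it also prevents lactonisation of the C9 hydroxyl onto C19.

Step 31
Reactants: 38 9-acetate with C7 and C12 silyl ethers
Product: 41 CNP0233742.2 (target), via triol ester 39 (not isolated), via lactone epimers 40 (not isolated)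
Conditions: HF·pyridine, pyridine, THF, 0 °C → rt; then DBU, toluene, 40 °C
Reagents that add atoms: none
Why: Fluoride removes both silyl ethers, the freed C7 hydroxyl closes the γ-lactone onto the C19 methyl ester (5-exo-trig acyl substitution), and DBU-mediated enolisation should equilibrate C17 to the more stable epimer, in which the methyl group is trans to the bulky C9 branch and cis to the small C8 hydroxyl (17R), as in the target.

Compound list
1 | 2-methylcyclohexane-1,3-dione | CC1C(=O)CCCC1=O | starting material
2 | 2-allyl-2-methylcyclohexane-1,3-dione | C=CCC1(C)C(=O)CCCC1=O | intermediate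
3 | (2S,3S)-2-allyl-3-hydroxy-2-methylcyclohexan-1-one | O=C1CCC[C@H](O)[C@]1(C)CC=C | intermediate
4 | (2S,3S)-2-allyl-3-(tert-butyldimethylsilyloxy)-2-methylcyclohexan-1-one | O=C1CCC[C@H](O[Si](C)(C)C(C)(C)C)[C@]1(C)CC=C | intermediate
5 | (2S,3S)-2-allyl-3-(tert-butyldimethylsilyloxy)-2,6-dimethylcyclohexan-1-one (C11 epimers) | O=C1C(C)CC[C@H](O[Si](C)(C)C(C)(C)C)[C@]1(C)CC=C | intermediate
6 | (5S,6S)-6-allyl-5-(tert-butyldimethylsilyloxy)-2,6-dimethylcyclohex-2-en-1-one | O=C1C(C)=CC[C@H](O[Si](C)(C)C(C)(C)C)[C@]1(C)CC=C | intermediate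
7 | (5S,6S)-6-allyl-5-(tert-butyldimethylsilyloxy)-1-[(methoxymethoxy)methyl]-2,6-dimethylcyclohex-2-en-1-ol (C10 epimers) | OC1(COCOC)C(C)=CC[C@H](O[Si](C)(C)C(C)(C)C)[C@]1(C)CC=C | intermediate
8 | (4R,5S)-4-allyl-5-(tert-butyldimethylsilyloxy)-3-[(methoxymethoxy)methyl]-2,4-dimethylcyclohex-2-en-1-one | COCOCC1=C(C)C(=O)C[C@H](O[Si](C)(C)C(C)(C)C)[C@]1(C)CC=C | intermediate
9 | (4R,5S)-5-(tert-butyldimethylsilyloxy)-3-[(methoxymethoxy)methyl]-2,4-dimethyl-4-[(E)-prop-1-enyl]cyclohex-2-en-1-one | COCOCC1=C(C)C(=O)C[C@H](O[Si](C)(C)C(C)(C)C)[C@]1(C)/C=C/C | intermediate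
10 | ozonide (1,2,4-trioxolane) of the propenyl group of 9 | COCOCC1=C(C)C(=O)C[C@H](O[Si](C)(C)C(C)(C)C)[C@]1(C)C2OOC(C)O2 | intermediate
11 | (1R,6S)-6-(tert-butyldimethylsilyloxy)-2-[(methoxymethoxy)methyl]-1,3-dimethyl-4-oxocyclohex-2-ene-1-carbaldehyde (C2 aldehyde) | COCOCC1=C(C)C(=O)C[C@H](O[Si](C)(C)C(C)(C)C)[C@]1(C)C=O | intermediate
12 | O-diisopinocampheylborinate of 13 | COCOCC1=C(C)C(=O)C[C@H](O[Si](C)(C)C(C)(C)C)[C@]1(C)[C@H](OB([C@H]2C[C@H]3C[C@@H]([C@@H]2C)C3(C)C)[C@H]2C[C@H]3C[C@@H]([C@@H]2C)C3(C)C)CC=C | intermediate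
13 | (2R)-homoallylic alcohol: 11 with CHO replaced by (R)-CH(OH)CH2CH=CH2 | COCOCC1=C(C)C(=O)C[C@H](O[Si](C)(C)C(C)(C)C)[C@]1(C)[C@H](O)CC=C | intermediate
14 | (2R)-homoallylic acetate of 13 | COCOCC1=C(C)C(=O)C[C@H](O[Si](C)(C)C(C)(C)C)[C@]1(C)[C@H](OC(C)=O)CC=C | intermediate
15 | terminal ozonide of 14 | COCOCC1=C(C)C(=O)C[C@H](O[Si](C)(C)C(C)(C)C)[C@]1(C)[C@H](OC(C)=O)CC2OOCO2 | intermediate
16 | C4 aldehyde (2-acetoxy, C3H2, C4HO) | COCOCC1=C(C)C(=O)C[C@H](O[Si](C)(C)C(C)(C)C)[C@]1(C)[C@H](OC(C)=O)CC=O | intermediate
17 | C4 primary alcohol (2R acetate) | COCOCC1=C(C)C(=O)C[C@H](O[Si](C)(C)C(C)(C)C)[C@]1(C)[C@H](OC(C)=O)CCO | intermediate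
18 | C4 primary iodide (2R acetate) | COCOCC1=C(C)C(=O)C[C@H](O[Si](C)(C)C(C)(C)C)[C@]1(C)[C@H](OC(C)=O)CCI | intermediate
19 | phosphonoacetate with C12 enone and 14α-silyl ether (C5 epimers) | COCOCC1=C(C)C(=O)C[C@H](O[Si](C)(C)C(C)(C)C)[C@]1(C)[C@H](OC(C)=O)CCC(C(=O)OC)P(=O)(OC)OC | intermediate
20 | 14α-hydroxy enone phosphonoacetate | COCOCC1=C(C)C(=O)C[C@H](O)[C@]1(C)[C@H](OC(C)=O)CCC(C(=O)OC)P(=O)(OC)OC | intermediate
21 | 12β,14α-diol phosphonoacetate (C10=C11 alkene) | COCOCC1=C(C)[C@@H](O)C[C@H](O)[C@]1(C)[C@H](OC(C)=O)CCC(C(=O)OC)P(=O)(OC)OC | intermediate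
22 | 12β-tert-butyldimethylsilyl ether with free 14α-OH | COCOCC1=C(C)[C@@H](O[Si](C)(C)C(C)(C)C)C[C@H](O)[C@]1(C)[C@H](OC(C)=O)CCC(C(=O)OC)P(=O)(OC)OC | intermediate
23 | saturated ring (10α-H, 11β-methyl, 12β-OTBS, 14α-OH) phosphonoacetate | COCOC[C@H]1[C@@H](C)[C@@H](O[Si](C)(C)C(C)(C)C)C[C@H](O)[C@]1(C)[C@H](OC(C)=O)CCC(C(=O)OC)P(=O)(OC)OC | intermediate
24 | 2,14-diacetate phosphonoacetate (C1–C5, C9–C16 fragment) | COCOC[C@H]1[C@@H](C)[C@@H](O[Si](C)(C)C(C)(C)C)C[C@H](OC(C)=O)[C@]1(C)[C@H](OC(C)=O)CCC(C(=O)OC)P(=O)(OC)OC | intermediate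
25 | (S)-but-3-ene-1,2-diol | C=C[C@H](O)CO | starting material
26 | (S)-1,2-bis(tert-butyldimethylsilyloxy)but-3-ene | C=C[C@H](O[Si](C)(C)C(C)(C)C)CO[Si](C)(C)C(C)(C)C | intermediate
27 | (S)-2-(tert-butyldimethylsilyloxy)but-3-en-1-ol | C=C[C@H](O[Si](C)(C)C(C)(C)C)CO | intermediate
28 | (S)-2-(tert-butyldimethylsilyloxy)but-3-enal | C=C[C@H](O[Si](C)(C)C(C)(C)C)C=O | intermediate
29 | methyl (4S)-3-hydroxy-2-methyl-4-(tert-butyldimethylsilyloxy)hex-5-enoate (C8, C17 epimers) | C=C[C@H](O[Si](C)(C)C(C)(C)C)C(O)C(C)C(=O)OC | intermediate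
30 | methyl (4S)-3-(methoxymethoxy)-2-methyl-4-(tert-butyldimethylsilyloxy)hex-5-enoate | C=C[C@H](O[Si](C)(C)C(C)(C)C)C(OCOC)C(C)C(=O)OC | intermediate
31 | terminal ozonide of 30 | C1OOC(O1)[C@H](O[Si](C)(C)C(C)(C)C)C(OCOC)C(C)C(=O)OC | intermediate
32 | methyl 3-(methoxymethoxy)-2-methyl-5-oxo-4-(tert-butyldimethylsilyloxy)pentanoate (C6 aldehyde, C7 configuration of 25 retained) | O=C[C@H](O[Si](C)(C)C(C)(C)C)C(OCOC)C(C)C(=O)OC | intermediate
33 | open-chain enoate (C5=C6, ester trans to C7; 8,9-bis(methoxymethyl) ether) | COCOC[C@H]1[C@@H](C)[C@@H](O[Si](C)(C)C(C)(C)C)C[C@H](OC(C)=O)[C@]1(C)[C@H](OC(C)=O)CC/C(C(=O)OC)=C\[C@H](O[Si](C)(C)C(C)(C)C)C(OCOC)C(C)C(=O)OC | intermediate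
34 | 8,9-bis(bromomethyl) ether of 35 | BrCOC[C@H]1[C@@H](C)[C@@H](O[Si](C)(C)C(C)(C)C)C[C@H](OC(C)=O)[C@]1(C)[C@H](OC(C)=O)CC/C(C(=O)OC)=C\[C@H](O[Si](C)(C)C(C)(C)C)C(OCBr)C(C)C(=O)OC | intermediate
35 | open-chain 8,9-diol | OC[C@H]1[C@@H](C)[C@@H](O[Si](C)(C)C(C)(C)C)C[C@H](OC(C)=O)[C@]1(C)[C@H](OC(C)=O)CC/C(C(=O)OC)=C\[C@H](O[Si](C)(C)C(C)(C)C)C(O)C(C)C(=O)OC | intermediate
36 | keto aldehyde (C9 aldehyde, C8 β-keto ester) | O=C[C@H]1[C@@H](C)[C@@H](O[Si](C)(C)C(C)(C)C)C[C@H](OC(C)=O)[C@]1(C)[C@H](OC(C)=O)CC/C(C(=O)OC)=C\[C@H](O[Si](C)(C)C(C)(C)C)C(=O)C(C)C(=O)OC | intermediate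
37 | ten-membered carbocycle with cis-8α,9α-diol (C17 epimers) | COC(=O)/C1=C/[C@H](O[Si](C)(C)C(C)(C)C)[C@@](O)(C(C)C(=O)OC)[C@H](O)[C@H]2[C@@H](C)[C@@H](O[Si](C)(C)C(C)(C)C)C[C@H](OC(C)=O)[C@]2(C)[C@H](OC(C)=O)CC1 | intermediate
38 | 9-acetate of 37 | COC(=O)/C1=C/[C@H](O[Si](C)(C)C(C)(C)C)[C@@](O)(C(C)C(=O)OC)[C@H](OC(C)=O)[C@H]2[C@@H](C)[C@@H](O[Si](C)(C)C(C)(C)C)C[C@H](OC(C)=O)[C@]2(C)[C@H](OC(C)=O)CC1 | intermediate
39 | desilylated 7,8,12-triol methyl ester | COC(=O)/C1=C/[C@H](O)[C@@](O)(C(C)C(=O)OC)[C@H](OC(C)=O)[C@H]2[C@@H](C)[C@@H](O)C[C@H](OC(C)=O)[C@]2(C)[C@H](OC(C)=O)CC1 | intermediate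
40 | 7,19-lactone as C17 epimer mixture | COC(=O)/C1=C/[C@@H]2OC(=O)C(C)[C@@]2(O)[C@H](OC(C)=O)[C@H]2[C@@H](C)[C@@H](O)C[C@H](OC(C)=O)[C@]2(C)[C@H](OC(C)=O)CC1 | intermediate
41 | CNP0233742.2 | COC(=O)/C1=C/[C@@H]2OC(=O)[C@H](C)[C@@]2(O)[C@H](OC(C)=O)[C@H]2[C@@H](C)[C@@H](O)C[C@H](OC(C)=O)[C@]2(C)[C@H](OC(C)=O)CC1 | target

Total step count: 31. Longest linear sequence: 25 steps (steps 1–19, then 26–31).

Steps most likely to fail

Step 29 (key step). What may go wrong: reductive cleavage of the C7–O bond next to the ketyl, ketyl addition to the C5=C6 enoate, intermolecular coupling, or closure to the wrong diol diastereomer. Fallback: the same bond would be closed as an alkene and oxygenated afterwards. Keto aldehyde 36 would be treated with low-valent titanium (TiCl3(DME)1.5, Zn(Cu), DME, reflux, syringe-pump addition; McMurry coupling) to give the ring-cis macrocyclic (8Z)-8,9-alkene F1. Catalytic OsO4 with N-methylmorpholine N-oxide would then dihydroxylate this electron-rich trisubstituted alkene, not the enoate, from the face anti to the allylic C7 silyloxy group; this syn addition should give cis-diol 37, where the route is rejoined.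

Step 18. What may go wrong: the hindered tetrasubstituted alkene resists hydrogenation, the catalyst is sequestered by the phosphonate, or hydrogen is delivered to the β face. Fallback: the alkene would be reduced earlier, while it is still conjugated to the C12 ketone. β-Hydroxy enone 20 would be hydrogenated with the cationic rhodium catalyst [Rh(nbd)(dppb)]BF4 under H2 pressure, directed by the C14 hydroxyl, to the saturated 14α-hydroxy ketone F2. Evans–Saksena reduction with Me4NBH(OAc)3 would give the saturated 12β,14α-diol F3, and selective silylation of the C12 hydroxyl (TBSCl, imidazole) would return to 23.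

Step 16. What may go wrong: acetyl migration from O2 to the free C14 hydroxyl removes the directing group, or intramolecular hydride delivery to the hindered conjugated ketone is slow, so that facial selectivity is lost. Fallback: the order of steps 15 and 16 would be inverted and the reduction run under reagent control. Ketone 19 would be reduced with the (R)-2-methyl-CBS-oxazaborolidine catalyst and BH3·SMe2 (Corey–Bakshi–Shibata reduction, the alkenyl side acting as the large substituent, hydride to the α face) to the 12β-allylic alcohol with 14α-silyl ether F4. HF·pyridine would then remove the C14 silyl group to give diol 21, where the route is rejoined.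

Further compounds
F1 | step 29 | macrocyclic (8Z)-8,9-alkene | COC(=O)/C1=C/[C@H](O[Si](C)(C)C(C)(C)C)/C(C(C)C(=O)OC)=C\[C@H]2[C@@H](C)[C@@H](O[Si](C)(C)C(C)(C)C)C[C@H](OC(C)=O)[C@]2(C)[C@H](OC(C)=O)CC1
F2 | step 18 | saturated 14α-hydroxy ketone | COCOC[C@H]1[C@@H](C)C(=O)C[C@H](O)[C@]1(C)[C@H](OC(C)=O)CCC(C(=O)OC)P(=O)(OC)OC
F3 | step 18 | saturated 12β,14α-diol | COCOC[C@H]1[C@@H](C)[C@@H](O)C[C@H](O)[C@]1(C)[C@H](OC(C)=O)CCC(C(=O)OC)P(=O)(OC)OC
F4 | step 16 | 12β-allylic alcohol with 14α-silyl ether | COCOCC1=C(C)[C@@H](O)C[C@H](O[Si](C)(C)C(C)(C)C)[C@]1(C)[C@H](OC(C)=O)CCC(C(=O)OC)P(=O)(OC)OC
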